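**Retrosynthetic overview**
1. Target 16 ⇒ bis(O-prenyl) ether 13. Both C-prenyl groups trace back to C–O bonds: an ortho-Claisen on ring A gives the 1,1-dimethylallyl group, and a Claisen–Cope on ring B gives the C4 prenyl group.
2. 13 ⇒ allylbenzofuran 8 + bromophenol 11 by B-alkyl Suzuki coupling. The allyl group of eugenol supplies the whole C3 linker.
3. 8 ⇒ 5 (OMe exchanged for O-prenyl) ⇒ eugenol 1 + two-carbon unit 2. The key step closes the furan through the O1–C2 bond (C–O) in a one-flask sulfonium [3,3] annulation.
4. 11 ⇒ 4-bromoresorcinol 9 + prenyl bromide 6 (C–O bond).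
5. Ring order: both benzene rings are bought. The furan is the only ring built, and it is built first (step 1).

Assumption: the target SMILES has no stereocentre and no E/Z-stereogenic double bond, so the compound is achiral and no enantiomer has to be selected. The stereocentres in racemic 2 and in transient 3, 4 and 15 are all lost.

**Step 1**
Reactants: 1 eugenol (4-allyl-2-methoxyphenol); 2 phenyl vinyl sulfoxide (racemic)
Product: 5 5-allyl-7-methoxybenzofuran, via aryloxysulfonium trifluoroacetate 3 (not isolated), via 2-phenylthio-2,3-dihydrobenzofuran 4 (not isolated)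
Conditions: 2 (1.3 equiv), (CF3CO)2O (2.5 equiv), CH2Cl2, −40 °C → rt, 2 h; then TsOH (20 mol %), 40 °C, 2 h
Reagents that add atoms: none
Why: Proposed new method: TFAA-activated 2 is captured at sulfur by the phenol oxygen (interrupted Pummerer) to give 3, whose charge-accelerated [3,3]-sigmatropic shift joins the vinyl terminus to the only free ortho carbon, after which rearomatisation places the phenol OH next to the new thionium carbon so that the furan ring closes by C–O bond formation to O,S-acetal 4, and acid-driven loss of PhSH (trapped by the excess TFAA) aromatises it to 5; the closest known reaction type is the extended-Pummerer/[3,3] benzofuran annulation of phenols with ketene dithioacetal monoxides and substituted alkenyl or alkynyl sulfoxides, which leaves a thio or carbon substituent on the furan, whereas the parent vinyl sulfoxide as a traceless two-carbon unit for a 2,3-unsubstituted benzofuran on an allyl-bearing guaiacol is untested.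

**Step 2**
Reactants: 5 5-allyl-7-methoxybenzofuran; 6 prenyl bromide (1-bromo-3-methylbut-2-ene)
Product: 8 5-allyl-7-(3-methylbut-2-enyloxy)benzofuran, via sodium aryloxide 7 (not isolated)
Conditions: EtSNa (2 equiv), DMF, 130 °C, 3 h; cool to 0 °C; then 6 (3 equiv), rt, 2 h
Reagents that add atoms: none
Why: The soft thiolate cleaves the aryl methyl ether by SN2 at methyl (the 7-olate flanked by the furan oxygen is a good leaving group, and the allyl group and furan are inert to thiolate), and aryloxide 7 is then O-alkylated in the same DMF solution (Williamson ether synthesis).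

**Step 3**
Reactants: 9 4-bromoresorcinol; 6 prenyl bromide
Product: 11 2-bromo-5-(3-methylbut-2-enyloxy)phenol, via disodium diolate 10 (not isolated)
Conditions: NaH (2.1 equiv), DMF, 0 °C; then 6 (1.0 equiv, slow addition), 0 °C → rt; 1 M HCl work-up
Reagents that add atoms: none
Why: In dianion 10 the phenoxide para to Br is the more basic and less hindered one, so one equivalent of 6 reacts there first (Williamson ether synthesis, with DMF favouring O- over C-alkylation), and the remaining o-bromophenoxide is the poorest nucleophile in the flask, which limits bis-alkylation.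

**Step 4**
Reactants: 8 5-allyl-7-(3-methylbut-2-enyloxy)benzofuran; 11 2-bromo-5-(3-methylbut-2-enyloxy)phenol
Product: 13 2-{3-[7-(3-methylbut-2-enyloxy)benzofuran-5-yl]propyl}-5-(3-methylbut-2-enyloxy)phenol, via B-alkyl-9-BBN borane 12 (not isolated)
Conditions: 8, 9-BBN (1.1 equiv), THF, 0 °C → rt, 3 h; then 11 (0.9 equiv), SPhos Pd G3 (3 mol %), aq. K3PO4 (3.5 equiv), THF/DMF, 50 °C, 12 h
Reagents that add atoms: none
Why: 9-BBN hydroborates only the monosubstituted allyl C=C in the anti-Markovnikov sense (the trisubstituted prenyl C=C and the furan react far more slowly), and B-alkyl Suzuki–Miyaura coupling of 12 with the aryl bromide, using an electron-rich biaryl phosphine that handles the electron-rich bromophenoxide at 50 °C where Pd(0) does not ionise aryl prenyl ethers, gives the complete 1,3-diarylpropane.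

**Step 5**
Reactants: 13 bis(prenyl ether)
Product: 16 5-{3-[2,4-dihydroxy-5-(2-methylbut-3-en-2-yl)phenyl]propyl}-4-(3-methylbut-2-enyl)benzofuran-7-ol (target), via ring-A-rearranged monoether 14 (not isolated), via ring-B ortho-dienone 15 (not isolated)
Conditions: PhNEt2 (0.05 M), 200 °C (sealed tube), 2 h, Ar
Reagents that add atoms: none
Why: Two aromatic Claisen rearrangements run in one heating: on ring A the [3,3] shift goes to C5 (away from the meta-OH donor and the crowded C3) and enolisation gives the 1,1-dimethylallyl phenol 14, while on ring B the first [3,3] shift gives the crowded C6 dienone 15, which undergoes a Cope shift to C4 faster than it enolises (tandem Claisen–Cope, i.e. para-Claisen) and then tautomerises to the normal C4-prenyl phenol, so no stereocentre remains.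

**Compound list**
1 | eugenol (4-allyl-2-methoxyphenol) | C=CCc1ccc(O)c(OC)c1 | starting material
2 | phenyl vinyl sulfoxide (racemic) | C=CS(=O)c1ccccc1 | starting material
3 | (4-allyl-2-methoxyphenoxy)(phenyl)(vinyl)sulfonium trifluoroacetate (racemic) | C=CCc1ccc(O[S+](C=C)c2ccccc2)c(OC)c1.[O-]C(=O)C(F)(F)F | intermediate
4 | 5-allyl-7-methoxy-2-(phenylthio)-2,3-dihydrobenzofuran (racemic) | C=CCc1cc(OC)c2OC(Sc3ccccc3)Cc2c1 | intermediate
5 | 5-allyl-7-methoxybenzofuran | C=CCc1cc(OC)c2occc2c1 | intermediate
6 | prenyl bromide (1-bromo-3-methylbut-2-ene) | CC(C)=CCBr | starting material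
7 | sodium 5-allylbenzofuran-7-olate | C=CCc1cc([O-])c2occc2c1.[Na+] | intermediate
8 | 5-allyl-7-(3-methylbut-2-enyloxy)benzofuran | C=CCc1cc(OCC=C(C)C)c2occc2c1 | intermediate
9 | 4-bromoresorcinol (4-bromobenzene-1,3-diol) | Oc1ccc(Br)c(O)c1 | starting material
10 | disodium 4-bromobenzene-1,3-diolate | [O-]c1ccc(Br)c([O-])c1.[Na+].[Na+] | intermediate
11 | 2-bromo-5-(3-methylbut-2-enyloxy)phenol | CC(C)=CCOc1ccc(Br)c(O)c1 | intermediate
12 | 9-{3-[7-(3-methylbut-2-enyloxy)benzofuran-5-yl]propyl}-9-borabicyclo[3.3.1]nonane | CC(C)=CCOc1cc(CCCB2C3CCCC2CCC3)cc2ccoc12 | intermediate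
13 | 2-{3-[7-(3-methylbut-2-enyloxy)benzofuran-5-yl]propyl}-5-(3-methylbut-2-enyloxy)phenol | CC(C)=CCOc1ccc(CCCc2cc(OCC=C(C)C)c3occc3c2)c(O)c1 | intermediate
14 | 4-(2-methylbut-3-en-2-yl)-6-{3-[7-(3-methylbut-2-enyloxy)benzofuran-5-yl]propyl}benzene-1,3-diol | C=CC(C)(C)c1cc(CCCc2cc(OCC=C(C)C)c3occc3c2)c(O)cc1O | intermediate
15 | 5-{3-[2,4-dihydroxy-5-(2-methylbut-3-en-2-yl)phenyl]propyl}-6-(2-methylbut-3-en-2-yl)benzofuran-7(6H)-one (racemic) | O=C1c2occc2C=C(CCCc2cc(C(C)(C)C=C)c(O)cc2O)C1C(C)(C)C=C | intermediate
16 | CNP0288359.0, 5-{3-[2,4-dihydroxy-5-(2-methylbut-3-en-2-yl)phenyl]propyl}-4-(3-methylbut-2-enyl)benzofuran-7-ol (achiral) | C=CC(C)(C)c1cc(CCCc2cc(O)c3occc3c2CC=C(C)C)c(O)cc1O | target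

**Totals:** 5 steps in all. The longest linear sequence is 4 steps (1 → 5 → 8 → 13 → 16).

**Three steps most likely to fail**

Risk A, step 1 (the proposed new annulation). Trifluoroacetate may add to activated 2 (additive Pummerer) before the phenol is captured, or 4 may not give up PhSH cleanly. The fallback uses known chemistry, sets out from 1 and comes back at 5. Eugenol 1 is O-alkylated with bromoacetaldehyde diethyl acetal (K2CO3, DMF, 120 °C) to give 4-allyl-1-(2,2-diethoxyethoxy)-2-methoxybenzene F1. This is cyclodehydrated with Amberlyst-15 in refluxing chlorobenzene (the classical aryloxyacetal benzofuran synthesis) to give 5. It costs one more step.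

Risk B, step 3 (site selectivity between the two OH groups of 9, and C-prenylation of the dianion). The fallback replaces selectivity by a pre-differentiated resorcinol. It sets out from 6, with a purchased monoester in place of 9, and comes back at 11.
- 3-hydroxyphenyl benzoate F2 is brominated para to its free OH (NBS, MeCN, 0 °C) to give 2-bromo-5-hydroxyphenyl benzoate F3.
- The only free OH is alkylated with 6 (K2CO3, acetone) to give 2-bromo-5-(3-methylbut-2-enyloxy)phenyl benzoate F4.
- Methanolysis (K2CO3, MeOH, rt) gives 11.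

It costs two more steps.

Risk C, step 5 (two rearrangements with different needs in one flask). Ring B may enolise at the stage of 15 instead of undergoing the Cope shift. Ring A may give some C3 isomer, or its product may cyclise or rearrange further at 200 °C. The fallback decouples the two events. It sets out from 8, uses 11, and comes back at 16.
- 8 alone is heated (PhNEt2, 200 °C), and 5-allyl-4-(3-methylbut-2-enyl)benzofuran-7-ol F5 is purified from regioisomers at this small-molecule stage.
- 9-BBN (2.2 equiv, one equivalent being taken up by the OH) gives the O,C-bis(9-BBN) derivative F6.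
- F6 is coupled with 11 under the step 4 conditions to give 5-{3-[2-hydroxy-4-(3-methylbut-2-enyloxy)phenyl]propyl}-4-(3-methylbut-2-enyl)benzofuran-7-ol F7.
- The ring A ortho-Claisen is then run alone under milder water-accelerated conditions (EtOH–H2O 4:1, 130 °C, sealed tube) to give 16.

It costs two more steps.

**Further compounds**
F1 | step 1 | 4-allyl-1-(2,2-diethoxyethoxy)-2-methoxybenzene | C=CCc1ccc(OCC(OCC)OCC)c(OC)c1
F2 | step 3 | 3-hydroxyphenyl benzoate (resorcinol monobenzoate; purchased) | Oc1cccc(OC(=O)c2ccccc2)c1
F3 | step 3 | 2-bromo-5-hydroxyphenyl benzoate | Oc1ccc(Br)c(OC(=O)c2ccccc2)c1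
F4 | step 3 | 2-bromo-5-(3-methylbut-2-enyloxy)phenyl benzoate | CC(C)=CCOc1ccc(Br)c(OC(=O)c2ccccc2)c1
F5 | step 5 | 5-allyl-4-(3-methylbut-2-enyl)benzofuran-7-ol | C=CCc1cc(O)c2occc2c1CC=C(C)C
F6 | step 5 | 9-{3-[7-(9-borabicyclo[3.3.1]nonan-9-yloxy)-4-(3-methylbut-2-enyl)benzofuran-5-yl]propyl}-9-borabicyclo[3.3.1]nonane | CC(C)=CCc1c(CCCB2C3CCCC2CCC3)cc(OB2C3CCCC2CCC3)c2occc12
F7 | step 5 | 5-{3-[2-hydroxy-4-(3-methylbut-2-enyloxy)phenyl]propyl}-4-(3-methylbut-2-enyl)benzofuran-7-ol | CC(C)=CCOc1ccc(CCCc2cc(O)c3occc3c2CC=C(C)C)c(O)c1
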